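The cyclohexane (C5–C10, elemane numbering) is closed last, at the C7–C8 bond, by an intramolecular Barbier allylation. A 3-(chloromethyl)-4-alkoxybutenolide, which already is the lactone ring (O–C12–C11–C7–C6), is metalated at C13 and attacks the tethered C8 aldehyde through C7. The step exploits the homoallylic alcohol C13=C11–C7–C8–OH that straddles the junction of lactone and cyclohexane; one operation gives the carbocycle, the C7 and C8 carbinol centres and the exocyclic C11=C13 methylene. The precursor is an open C5–C10–C9–C8 chain on C6 of a tetronate; its C5 and C10 centres come from a dienolate Ireland–Claisen rearrangement relayed from C9 of (S)-glyceraldehyde acetonide.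

Key step: step 17

Remark: atom numbers follow the elemane convention: C10 is the quaternary carbon (methyl C14, vinyl C1=C2), C5 carries the isopropenyl group (C4, C3, C15), C6 the lactone oxygen, C7 the tertiary hydroxyl, C8 the secondary hydroxyl, C9 the ester, C11=C13 is the methylene and C12 the lactone carbonyl. The ester is read as the (Z)-2-methylbut-2-enoate (angelate), and (S)-2,2-dimethyl-1,3-dioxolane-4-carbaldehyde is taken as a catalogue compound.

Step 1
Reactants: 1 (S)-2,2-dimethyl-1,3-dioxolane-4-carbaldehyde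
Product: 2 (R)-4-ethynyl-2,2-dimethyl-1,3-dioxolane
Conditions: dimethyl (1-diazo-2-oxopropyl)phosphonate, K2CO3, MeOH, 0 °C to rt
Reagents that add atoms: dimethyl (1-diazo-2-oxopropyl)phosphonate, CC(=O)C(=[N+]=[N-])P(=O)(OC)OC
Why: Seyferth–Gilbert homologation with the Ohira–Bestmann reagent should turn the aldehyde into the terminal alkyne under carbonate conditions mild enough to leave the α-alkoxy centre (future C9) untouched.

Step 2
Reactants: 2 (R)-4-ethynyl-2,2-dimethyl-1,3-dioxolane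
Product: 3 methyl 3-[(4R)-2,2-dimethyl-1,3-dioxolan-4-yl]prop-2-ynoate
Conditions: n-BuLi, THF, −78 °C; ClCO2Me, −78 °C to 0 °C
Reagents that add atoms: methyl chloroformate, COC(=O)Cl
Why: C-acylation of the deprotonated terminal alkyne with a chloroformate is a standard route to ynoates and does not touch the stereocentre.

Step 3
Reactants: 3 methyl 3-[(4R)-2,2-dimethyl-1,3-dioxolan-4-yl]prop-2-ynoate
Product: 4 methyl (2Z)-3-[(4R)-2,2-dimethyl-1,3-dioxolan-4-yl]but-2-enoate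
Conditions: Me2CuLi (from CuI and MeLi), THF, −78 °C; aq. NH4Cl at −78 °C
Reagents that add atoms: lithium dimethylcuprate, [Li+].C[Cu-]C
Why: syn-Carbocupration of the ynoate by the Gilman cuprate with cold protonation should place the methyl group on C10 and leave the dioxolanyl group cis to the ester, which fixes the Z trisubstituted alkene.

Step 4
Reactants: 4 methyl (2Z)-3-[(4R)-2,2-dimethyl-1,3-dioxolan-4-yl]but-2-enoate
Product: 5 (2Z)-3-[(4R)-2,2-dimethyl-1,3-dioxolan-4-yl]but-2-en-1-ol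
Conditions: diisobutylaluminium hydride (DIBAL-H), CH2Cl2, −78 °C
Reagents that add atoms: none
Why: 1,2-Reduction of the enoate by DIBAL-H should give the allylic alcohol without change of the alkene geometry.

Step 5
Reactants: 5 (2Z)-3-[(4R)-2,2-dimethyl-1,3-dioxolan-4-yl]but-2-en-1-ol; 6 3-methylbut-2-enoic acid
Product: 7 (2Z)-3-[(4R)-2,2-dimethyl-1,3-dioxolan-4-yl]but-2-en-1-yl 3-methylbut-2-enoate
Conditions: DCC, DMAP (cat.), CH2Cl2, 0 °C to rt
Reagents that add atoms: none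
Why: Steglich esterification of a primary allylic alcohol; a shift of the acyl double bond out of conjugation would be harmless because both isomers lead to the same dienolate.

Step 6
Reactants: 7 (2Z)-3-[(4R)-2,2-dimethyl-1,3-dioxolan-4-yl]but-2-en-1-yl 3-methylbut-2-enoate
Product: 9 (2S,3S)-3-[(4R)-2,2-dimethyl-1,3-dioxolan-4-yl]-3-methyl-2-(prop-1-en-2-yl)pent-4-enoic acid, via trimethylsilyl ketene acetal 8 (not isolated)
Conditions: lithium diisopropylamide (LDA), THF, −78 °C; Me3SiCl, −78 °C to rt; aq. NH4Cl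
Reagents that add atoms: none
Why: Dienolate Ireland–Claisen rearrangement: γ-deprotonation of the s-cis enoate through a lithium-bridged transition state should put OSiMe3 cis to the isopropenyl group, the chair transition state with the Z allyl terminus (dioxolanyl axial, methyl equatorial) then sets C5 and C10 as (2S,3S), and C9 controls the face through allylic 1,3-strain (C9–H in the alkene plane, new bond anti to the C9–O bond).

Step 7
Reactants: 9 (2S,3S)-3-[(4R)-2,2-dimethyl-1,3-dioxolan-4-yl]-3-methyl-2-(prop-1-en-2-yl)pent-4-enoic acid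
Product: 10 (2S,3S)-3-[(4R)-2,2-dimethyl-1,3-dioxolan-4-yl]-N-methoxy-N,3-dimethyl-2-(prop-1-en-2-yl)pent-4-enamide
Conditions: MeNH(OMe)·HCl, EDC·HCl, HOBt (cat.), i-Pr2NEt, CH2Cl2, 0 °C to rt
Reagents that add atoms: N,O-dimethylhydroxylamine hydrochloride, CNOC.Cl
Why: Carbodiimide amidation to the Weinreb amide, which permits a single acylation of a carbon nucleophile in step 10.

Step 8
Reactants: 11 prop-2-yn-1-ol; 12 4-methoxybenzyl chloride
Product: 13 1-methoxy-4-[(prop-2-yn-1-yloxy)methyl]benzene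
Conditions: NaH, Bu4NI (cat.), THF, 0 °C to rt
Reagents that add atoms: none
Why: Williamson etherification of a primary alkoxide with a benzylic chloride.

Step 9
Reactants: 13 1-methoxy-4-[(prop-2-yn-1-yloxy)methyl]benzene
Product: 14 1-methoxy-4-[(propa-1,2-dien-1-yloxy)methyl]benzene
Conditions: KOtBu (cat.), THF, rt
Reagents that add atoms: none
Why: Base-catalysed propargyl-to-allenyl ether isomerisation, the standard preparation of alkoxyallenes.

Step 10
Reactants: 10 (2S,3S)-3-[(4R)-2,2-dimethyl-1,3-dioxolan-4-yl]-N-methoxy-N,3-dimethyl-2-(prop-1-en-2-yl)pent-4-enamide; 14 1-methoxy-4-[(propa-1,2-dien-1-yloxy)methyl]benzene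
Product: 16 (5S,6S)-6-[(4R)-2,2-dimethyl-1,3-dioxolan-4-yl]-3-[(4-methoxybenzyl)oxy]-6-methyl-5-(prop-1-en-2-yl)octa-1,2,7-trien-4-one, via lithiated alkoxyallene 15 (not isolated)
Conditions: 14, n-BuLi, THF, −40 °C; then 10, −78 °C; H2O (pH 7 buffer)
Reagents that add atoms: none
Why: α-Lithiation of the alkoxyallene and Weinreb ketone synthesis; the chelated tetrahedral adduct should prevent over-addition and keep the enolisable C5 centre masked until the cold quench.

Step 11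
Reactants: 16 (5S,6S)-6-[(4R)-2,2-dimethyl-1,3-dioxolan-4-yl]-3-[(4-methoxybenzyl)oxy]-6-methyl-5-(prop-1-en-2-yl)octa-1,2,7-trien-4-one
Product: 17 (4S,5S,6S)-6-[(4R)-2,2-dimethyl-1,3-dioxolan-4-yl]-3-[(4-methoxybenzyl)oxy]-6-methyl-5-(prop-1-en-2-yl)octa-1,2,7-trien-4-ol
Conditions: diisobutylaluminium hydride (DIBAL-H), THF, −78 °C; Rochelle salt work-up
Reagents that add atoms: none
Why: 1,2-Reduction under Felkin–Anh control: hydride should add anti to the quaternary C10 group of the α-centre C5, which gives the (S)-carbinol at C6.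

Step 12
Reactants: 17 (4S,5S,6S)-6-[(4R)-2,2-dimethyl-1,3-dioxolan-4-yl]-3-[(4-methoxybenzyl)oxy]-6-methyl-5-(prop-1-en-2-yl)octa-1,2,7-trien-4-ol
Product: 18 (5S)-3-(chloromethyl)-5-{(1S,2S)-2-[(4R)-2,2-dimethyl-1,3-dioxolan-4-yl]-2-methyl-1-(prop-1-en-2-yl)but-3-en-1-yl}-4-[(4-methoxybenzyl)oxy]furan-2(5H)-one
Conditions: PdCl2 (5 mol%), CuCl2 (2.2 equiv), NaOAc, CO (1 atm), THF, 0 °C to rt
Reagents that add atoms: carbon monoxide, [C-]#[O+]; copper dichloride, Cl[Cu]Cl
Why: PdCl2-catalysed chlorocyclocarbonylation of a 2,3-allenol: the alkoxycarbonyl-palladium species should add to the central allene carbon C11 and CuCl2 should cleave the resulting π-allyl complex at its CH2 terminus, which closes the lactone and installs the C13 chloride without touching C6.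

Step 13
Reactants: 18 (5S)-3-(chloromethyl)-5-{(1S,2S)-2-[(4R)-2,2-dimethyl-1,3-dioxolan-4-yl]-2-methyl-1-(prop-1-en-2-yl)but-3-en-1-yl}-4-[(4-methoxybenzyl)oxy]furan-2(5H)-one
Product: 19 (5S)-3-(chloromethyl)-5-[(1S,2S,3R)-2-ethenyl-3,4-dihydroxy-2-methyl-1-(prop-1-en-2-yl)butyl]-4-[(4-methoxybenzyl)oxy]furan-2(5H)-one
Conditions: AcOH/H2O (4:1), 35 °C
Reagents that add atoms: none
Why: Acid hydrolysis of the terminal acetonide under conditions that the vinylogous 4-methoxybenzyl ester and the allylic chloride should survive.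

Step 14
Reactants: 19 (5S)-3-(chloromethyl)-5-[(1S,2S,3R)-2-ethenyl-3,4-dihydroxy-2-methyl-1-(prop-1-en-2-yl)butyl]-4-[(4-methoxybenzyl)oxy]furan-2(5H)-one
Product: 20 (5S)-3-(chloromethyl)-5-[(1S,2S,3R)-2-ethenyl-3-hydroxy-2-methyl-1-(prop-1-en-2-yl)-4-(triethylsilyloxy)butyl]-4-[(4-methoxybenzyl)oxy]furan-2(5H)-one
Conditions: Et3SiCl (1.05 equiv), imidazole, CH2Cl2, −30 °C
Reagents that add atoms: chlorotriethylsilane, CC[Si](Cl)(CC)CC
Why: Selective silylation of the primary C8 hydroxyl over the secondary C9 hydroxyl, which is shielded by the quaternary C10.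

Step 15
Reactants: 20 (5S)-3-(chloromethyl)-5-[(1S,2S,3R)-2-ethenyl-3-hydroxy-2-methyl-1-(prop-1-en-2-yl)-4-(triethylsilyloxy)butyl]-4-[(4-methoxybenzyl)oxy]furan-2(5H)-one; 21 angelic acid, (2Z)-2-methylbut-2-enoic acid
Product: 23 (2R,3S,4S)-4-{(2S)-4-(chloromethyl)-3-[(4-methoxybenzyl)oxy]-5-oxo-2,5-dihydrofuran-2-yl}-3-ethenyl-3,5-dimethyl-1-(triethylsilyloxy)hex-5-en-2-yl (2Z)-2-methylbut-2-enoate, via angelic trichlorobenzoic anhydride 22 (not isolated)
Conditions: 21, 2,4,6-trichlorobenzoyl chloride, Et3N, toluene, rt; then 20, 80 °C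
Reagents that add atoms: none
Why: Yamaguchi-type esterification through the mixed anhydride, a method suited to hindered alcohols that should keep the Z geometry of the angelate.

Step 16
Reactants: 23 (2R,3S,4S)-4-{(2S)-4-(chloromethyl)-3-[(4-methoxybenzyl)oxy]-5-oxo-2,5-dihydrofuran-2-yl}-3-ethenyl-3,5-dimethyl-1-(triethylsilyloxy)hex-5-en-2-yl (2Z)-2-methylbut-2-enoate
Product: 24 (2R,3S,4S)-4-{(2S)-4-(chloromethyl)-3-[(4-methoxybenzyl)oxy]-5-oxo-2,5-dihydrofuran-2-yl}-3-ethenyl-3,5-dimethyl-1-oxohex-5-en-2-yl (2Z)-2-methylbut-2-enoate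
Conditions: (COCl)2, DMSO, CH2Cl2, −78 °C to −40 °C; Et3N, to 0 °C
Reagents that add atoms: none
Why: Swern oxidation applied directly to the primary triethylsilyl ether: the chlorosulfonium salt should cleave the silyl ether in situ and the alkoxysulfonium ion is then oxidised to the aldehyde, so that the epimerisable C9 centre sees only cold Et3N.

Step 17
Reactants: 24 (2R,3S,4S)-4-{(2S)-4-(chloromethyl)-3-[(4-methoxybenzyl)oxy]-5-oxo-2,5-dihydrofuran-2-yl}-3-ethenyl-3,5-dimethyl-1-oxohex-5-en-2-yl (2Z)-2-methylbut-2-enoate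
Product: 26 (3aS,4S,5R,6S,7S,7aS)-6-ethenyl-4-hydroxy-3a-[(4-methoxybenzyl)oxy]-6-methyl-3-methylidene-2-oxo-7-(prop-1-en-2-yl)octahydro-1-benzofuran-5-yl (2Z)-2-methylbut-2-enoate, via allylindium dichloride 25 (not isolated)
Conditions: In powder, NaI (cat.), THF/H2O (3:1), rt
Reagents that add atoms: none
Why: Indium should insert into the C13–Cl bond (after iodide exchange) to give a 2-carbonyl-substituted allylindium, which adds to the tethered C8 aldehyde through its γ-carbon C7 in an SE2′ process via a metal-bridged six-membered transition state, so that C11=C13 becomes the exocyclic methylene. The closest known reaction type is the Barbier allylation of aldehydes with 3-(halomethyl)furan-2(5H)-ones and 2-(halomethyl)acrylates to β-substituted α-methylene-γ-butyrolactones, together with the γ-selective addition of γ-alkoxyallyl metals. The cyclohexane closes in a 6-exo-trig mode onto the carbonyl carbon, with the lactone ring already in place. C7 is controlled by C6, because the four-atom tether can reach only the butenolide face syn to C5, which gives the cis ring fusion with the C7 oxygen on the α face. C8 is controlled by the chair-like transition state in which isopropenyl, vinyl and the C9 angelate are equatorial and the metal-bound carbonyl oxygen is pseudo-equatorial, away from the axial C10 methyl and the axial lactone oxygen, which gives the 8α-hydroxyl trans to C11. The step needs γ- over α-attack, secured by ring size (six against eight), and tolerance of the α-acyloxy aldehyde and the angelate, secured by the neutral aqueous conditions.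

Step 18
Reactants: 26 (3aS,4S,5R,6S,7S,7aS)-6-ethenyl-4-hydroxy-3a-[(4-methoxybenzyl)oxy]-6-methyl-3-methylidene-2-oxo-7-(prop-1-en-2-yl)octahydro-1-benzofuran-5-yl (2Z)-2-methylbut-2-enoate
Product: 27 (3aS,4S,5R,6S,7S,7aS)-6-ethenyl-3a,4-dihydroxy-6-methyl-3-methylidene-2-oxo-7-(prop-1-en-2-yl)octahydro-1-benzofuran-5-yl (2Z)-2-methylbut-2-enoate (CNP0114166.3)
Conditions: DDQ, CH2Cl2/pH 7 phosphate buffer (10:1), 0 °C
Reagents that add atoms: none
Why: Oxidative cleavage of the 4-methoxybenzyl ether by DDQ in wet solvent should free the tertiary C7 hydroxyl under neutral conditions that tolerate the angelate, the three alkenes and the α-methylene lactone.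

Compound list
1 | (S)-2,2-dimethyl-1,3-dioxolane-4-carbaldehyde | CC1(C)OC[C@@H](C=O)O1 | starting material
2 | (R)-4-ethynyl-2,2-dimethyl-1,3-dioxolane | CC1(C)OC[C@@H](C#C)O1 | intermediate
3 | methyl 3-[(4R)-2,2-dimethyl-1,3-dioxolan-4-yl]prop-2-ynoate | CC1(C)OC[C@@H](C#CC(=O)OC)O1 | intermediate
4 | methyl (2Z)-3-[(4R)-2,2-dimethyl-1,3-dioxolan-4-yl]but-2-enoate | CC1(C)OC[C@@H](/C(C)=C\C(=O)OC)O1 | intermediate
5 | (2Z)-3-[(4R)-2,2-dimethyl-1,3-dioxolan-4-yl]but-2-en-1-ol | CC1(C)OC[C@@H](/C(C)=C\CO)O1 | intermediate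
6 | 3-methylbut-2-enoic acid | CC(C)=CC(O)=O | starting material
7 | (2Z)-3-[(4R)-2,2-dimethyl-1,3-dioxolan-4-yl]but-2-en-1-yl 3-methylbut-2-enoate | CC1(C)OC[C@@H](/C(C)=C\COC(=O)C=C(C)C)O1 | intermediate
8 | (1Z)-1-{[(2Z)-3-[(4R)-2,2-dimethyl-1,3-dioxolan-4-yl]but-2-en-1-yl]oxy}-3-methyl-1-(trimethylsilyloxy)buta-1,3-diene | CC1(C)OC[C@@H](/C(C)=C\CO/C(O[Si](C)(C)C)=C/C(C)=C)O1 | intermediate
9 | (2S,3S)-3-[(4R)-2,2-dimethyl-1,3-dioxolan-4-yl]-3-methyl-2-(prop-1-en-2-yl)pent-4-enoic acid | C=C[C@@](C)([C@H](C(C)=C)C(O)=O)[C@@H]1COC(C)(C)O1 | intermediate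
10 | (2S,3S)-3-[(4R)-2,2-dimethyl-1,3-dioxolan-4-yl]-N-methoxy-N,3-dimethyl-2-(prop-1-en-2-yl)pent-4-enamide | C=C[C@@](C)([C@H](C(C)=C)C(=O)N(C)OC)[C@@H]1COC(C)(C)O1 | intermediate
11 | prop-2-yn-1-ol | C#CCO | starting material
12 | 4-methoxybenzyl chloride | COc1ccc(CCl)cc1 | starting material
13 | 1-methoxy-4-[(prop-2-yn-1-yloxy)methyl]benzene | C#CCOCc1ccc(OC)cc1 | intermediate
14 | 1-methoxy-4-[(propa-1,2-dien-1-yloxy)methyl]benzene | C=C=COCc1ccc(OC)cc1 | intermediate
15 | 1-lithio-1-[(4-methoxybenzyl)oxy]propa-1,2-diene | [Li]C(OCc1ccc(OC)cc1)=C=C | intermediate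
16 | (5S,6S)-6-[(4R)-2,2-dimethyl-1,3-dioxolan-4-yl]-3-[(4-methoxybenzyl)oxy]-6-methyl-5-(prop-1-en-2-yl)octa-1,2,7-trien-4-one | C=C[C@@](C)([C@H](C(C)=C)C(=O)C(OCc2ccc(OC)cc2)=C=C)[C@@H]1COC(C)(C)O1 | intermediate
17 | (4S,5S,6S)-6-[(4R)-2,2-dimethyl-1,3-dioxolan-4-yl]-3-[(4-methoxybenzyl)oxy]-6-methyl-5-(prop-1-en-2-yl)octa-1,2,7-trien-4-ol | C=C[C@@](C)([C@H](C(C)=C)[C@H](O)C(OCc2ccc(OC)cc2)=C=C)[C@@H]1COC(C)(C)O1 | intermediate
18 | (5S)-3-(chloromethyl)-5-{(1S,2S)-2-[(4R)-2,2-dimethyl-1,3-dioxolan-4-yl]-2-methyl-1-(prop-1-en-2-yl)but-3-en-1-yl}-4-[(4-methoxybenzyl)oxy]furan-2(5H)-one | C=C[C@@](C)([C@H](C(C)=C)[C@@H]2OC(=O)C(CCl)=C2OCc3ccc(OC)cc3)[C@@H]1COC(C)(C)O1 | intermediate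
19 | (5S)-3-(chloromethyl)-5-[(1S,2S,3R)-2-ethenyl-3,4-dihydroxy-2-methyl-1-(prop-1-en-2-yl)butyl]-4-[(4-methoxybenzyl)oxy]furan-2(5H)-one | C=C[C@@](C)([C@H](C(C)=C)[C@@H]2OC(=O)C(CCl)=C2OCc3ccc(OC)cc3)[C@@H](O)CO | intermediate
20 | (5S)-3-(chloromethyl)-5-[(1S,2S,3R)-2-ethenyl-3-hydroxy-2-methyl-1-(prop-1-en-2-yl)-4-(triethylsilyloxy)butyl]-4-[(4-methoxybenzyl)oxy]furan-2(5H)-one | C=C[C@@](C)([C@H](C(C)=C)[C@@H]2OC(=O)C(CCl)=C2OCc3ccc(OC)cc3)[C@@H](O)CO[Si](CC)(CC)CC | intermediate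
21 | angelic acid, (2Z)-2-methylbut-2-enoic acid | C/C=C(/C)C(O)=O | starting material
22 | (2Z)-2-methylbut-2-enoic 2,4,6-trichlorobenzoic anhydride | C/C=C(/C)C(=O)OC(=O)c1c(Cl)cc(Cl)cc1Cl | intermediate
23 | (2R,3S,4S)-4-{(2S)-4-(chloromethyl)-3-[(4-methoxybenzyl)oxy]-5-oxo-2,5-dihydrofuran-2-yl}-3-ethenyl-3,5-dimethyl-1-(triethylsilyloxy)hex-5-en-2-yl (2Z)-2-methylbut-2-enoate | C=C[C@@](C)([C@H](C(C)=C)[C@@H]2OC(=O)C(CCl)=C2OCc3ccc(OC)cc3)[C@H](CO[Si](CC)(CC)CC)OC(=O)/C(C)=C\C | intermediate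
24 | (2R,3S,4S)-4-{(2S)-4-(chloromethyl)-3-[(4-methoxybenzyl)oxy]-5-oxo-2,5-dihydrofuran-2-yl}-3-ethenyl-3,5-dimethyl-1-oxohex-5-en-2-yl (2Z)-2-methylbut-2-enoate | C=C[C@@](C)([C@H](C(C)=C)[C@@H]2OC(=O)C(CCl)=C2OCc3ccc(OC)cc3)[C@H](C=O)OC(=O)/C(C)=C\C | intermediate
25 | allylindium dichloride formed from 24 at C13 (InCl2 in place of Cl) | C=C[C@@](C)([C@H](C(C)=C)[C@@H]2OC(=O)C(C[In](Cl)Cl)=C2OCc3ccc(OC)cc3)[C@H](C=O)OC(=O)/C(C)=C\C | intermediate
26 | (3aS,4S,5R,6S,7S,7aS)-6-ethenyl-4-hydroxy-3a-[(4-methoxybenzyl)oxy]-6-methyl-3-methylidene-2-oxo-7-(prop-1-en-2-yl)octahydro-1-benzofuran-5-yl (2Z)-2-methylbut-2-enoate | C=C[C@@]1(C)[C@H](C(=C)C)[C@@H]2OC(=O)C(=C)[C@]2(OCc3ccc(OC)cc3)[C@@H](O)[C@@H]1OC(=O)/C(C)=C\C | intermediate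
27 | (3aS,4S,5R,6S,7S,7aS)-6-ethenyl-3a,4-dihydroxy-6-methyl-3-methylidene-2-oxo-7-(prop-1-en-2-yl)octahydro-1-benzofuran-5-yl (2Z)-2-methylbut-2-enoate (CNP0114166.3) | C=C[C@@]1(C)[C@H](C(=C)C)[C@@H]2OC(=O)C(=C)[C@]2(O)[C@@H](O)[C@@H]1OC(=O)/C(C)=C\C | target

Total step count: 18. Longest linear sequence: 16 steps (steps 1 to 7 and 10 to 18, from 1).

Steps most likely to fail

Step 17. The allylindium may be protonated before it cyclises (net reduction of the chloride), the insertion into the allylic chloride may be slow, or the aldehyde face may be poorly differentiated. The fallback replaces the Barbier reaction by an intramolecular allylboration. It sets out from 23: Miyaura-type borylation of the allylic chloride (B2pin2, Pd2(dba)3, toluene, 50 °C) should give the allyl pinacolboronate F1, and direct Swern oxidation as in step 16 the boronate aldehyde F2. F2 should cyclise on warming (Sc(OTf)3 if needed) through the closed chair transition state of an allylboration, and aqueous work-up of the borate comes back to the route at 26.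

Step 12. The alkoxyallene may be hydrolysed or cycloisomerised by the Lewis- and Brønsted-acidic medium before carbonylation, and the isopropenyl or vinyl group may be carbonylated in competition. The fallback builds the tetronate from a propiolate instead of an allene. It sets out from 10: addition of lithiated methyl propiolate (THF, −78 °C) should give the ynone F3, and Felkin–Anh-selective reduction (DIBAL-H, or a Corey–Bakshi–Shibata reduction) the propargylic alcohol F4. Conjugate addition of 4-methoxybenzyl alcohol (cat. NaH, THF) with lactonisation should give the 3-unsubstituted tetronate F5, iodination with N-iodosuccinimide the 3-iodotetronate F6, and Stille coupling with (tributylstannyl)methanol (Pd(PPh3)4, dioxane, 80 °C) the 3-(hydroxymethyl)tetronate F7. MsCl, Et3N and LiCl then come back to the route at 18.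

Step 6. The lithium dienolate may form with mixed geometry, a boat transition state may compete because the dioxolanyl group is axial, or the facial control by C9 may be weak; each would erode the C5/C10 diastereoselectivity.

Further compounds
F1 | step 17 | (2R,3S,4S)-3-ethenyl-4-{(2S)-3-[(4-methoxybenzyl)oxy]-5-oxo-4-[(4,4,5,5-tetramethyl-1,3,2-dioxaborolan-2-yl)methyl]-2,5-dihydrofuran-2-yl}-3,5-dimethyl-1-(triethylsilyloxy)hex-5-en-2-yl (2Z)-2-methylbut-2-enoate | C=C[C@@](C)([C@H](C(C)=C)[C@@H]2OC(=O)C(CB4OC(C)(C)C(C)(C)O4)=C2OCc3ccc(OC)cc3)[C@H](CO[Si](CC)(CC)CC)OC(=O)/C(C)=C\C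
F2 | step 17 | (2R,3S,4S)-3-ethenyl-4-{(2S)-3-[(4-methoxybenzyl)oxy]-5-oxo-4-[(4,4,5,5-tetramethyl-1,3,2-dioxaborolan-2-yl)methyl]-2,5-dihydrofuran-2-yl}-3,5-dimethyl-1-oxohex-5-en-2-yl (2Z)-2-methylbut-2-enoate | C=C[C@@](C)([C@H](C(C)=C)[C@@H]2OC(=O)C(CB4OC(C)(C)C(C)(C)O4)=C2OCc3ccc(OC)cc3)[C@H](C=O)OC(=O)/C(C)=C\C
F3 | step 12 | methyl (5S,6S)-6-[(4R)-2,2-dimethyl-1,3-dioxolan-4-yl]-6-methyl-4-oxo-5-(prop-1-en-2-yl)oct-7-en-2-ynoate | C=C[C@@](C)([C@H](C(C)=C)C(=O)C#CC(=O)OC)[C@@H]1COC(C)(C)O1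
F4 | step 12 | methyl (4S,5S,6S)-6-[(4R)-2,2-dimethyl-1,3-dioxolan-4-yl]-4-hydroxy-6-methyl-5-(prop-1-en-2-yl)oct-7-en-2-ynoate | C=C[C@@](C)([C@H](C(C)=C)[C@H](O)C#CC(=O)OC)[C@@H]1COC(C)(C)O1
F5 | step 12 | (5S)-5-{(1S,2S)-2-[(4R)-2,2-dimethyl-1,3-dioxolan-4-yl]-2-methyl-1-(prop-1-en-2-yl)but-3-en-1-yl}-4-[(4-methoxybenzyl)oxy]furan-2(5H)-one | C=C[C@@](C)([C@H](C(C)=C)[C@@H]2OC(=O)C=C2OCc3ccc(OC)cc3)[C@@H]1COC(C)(C)O1
F6 | step 12 | (5S)-5-{(1S,2S)-2-[(4R)-2,2-dimethyl-1,3-dioxolan-4-yl]-2-methyl-1-(prop-1-en-2-yl)but-3-en-1-yl}-3-iodo-4-[(4-methoxybenzyl)oxy]furan-2(5H)-one | C=C[C@@](C)([C@H](C(C)=C)[C@@H]2OC(=O)C(I)=C2OCc3ccc(OC)cc3)[C@@H]1COC(C)(C)O1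
F7 | step 12 | (5S)-5-{(1S,2S)-2-[(4R)-2,2-dimethyl-1,3-dioxolan-4-yl]-2-methyl-1-(prop-1-en-2-yl)but-3-en-1-yl}-3-(hydroxymethyl)-4-[(4-methoxybenzyl)oxy]furan-2(5H)-one | C=C[C@@](C)([C@H](C(C)=C)[C@@H]2OC(=O)C(CO)=C2OCc3ccc(OC)cc3)[C@@H]1COC(C)(C)O1
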